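**Strategy.** Everything rests on cutting the γ-lactone ring (O–C8–C7–C11–C12; germacrane numbering) at C7–C11 and C8–O. C7 and C8 then carry only H and one CH2 arm each (C6, C9), so C5–C6–C7–C8–C9 can be drawn as the ring of meso cis-cyclopent-4-ene-1,3-diyl diacetate. One palladium-catalysed, ligand-controlled annulation with the dianion of diethylphosphonoacetic acid forms both bonds: C-allylation fixes C7, carboxylate O-allylation closes the lactone at C8 (cis; C8 is later equilibrated to trans). Ozonolysis of C9=C5 releases the two arms, olefinations build C4=C5 and close the ten-membered ring at C1=C10, and the C11 phosphonate finally becomes the exocyclic methylene.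

Key step: step 1

Numbering used for atom labels: ring C1–C10, lactone C7/C8, acrylate unit C11–C13, C14 on C10, C15 on C4.

Assumption: the (R,R)-enantiomer of the Trost ligand is taken to ionise the acetate at the (S)-configured carbon of 1 (Trost mnemonic); if the first run gives the antipode of 4, the (S,S)-ligand is used and nothing else changes.

Assumption: 9 and 22 are taken as commercial.

**Route**

Step 1
Reactants: 1 cis-3,5-diacetoxycyclopent-1-ene [(1R,3S)-cyclopent-4-ene-1,3-diyl diacetate; meso]; 2 diethylphosphonoacetic acid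
Product: 4 diethyl [(3aS,6aR)-2-oxo-3,3a,4,6a-tetrahydro-2H-cyclopenta[b]furan-3-yl]phosphonate (cis-fused; C3 epimers), via lithium carboxylate 3 (not isolated)
Conditions: 2, LiHMDS (2.05 equiv), THF, −78 → 0 °C; then 1, Pd2(dba)3·CHCl3 (2.5 mol %), (R,R)-DACH-phenyl Trost ligand (7.5 mol %), THF, 0 °C → rt, then 45 °C
Reagents that add atoms: none
Why: Proposed new method: the chiral Pd(0) complex should ionise one enantiotopic acetate of meso-1, and the carbanion of the dianion of 2 should attack the π-allyl terminus remote from the second acetate, anti to Pd (net retention), to give carboxylate 3; a second ionisation then lets the tethered carboxylate attack the proximal allyl terminus, again anti to Pd, so the C7–C11 and C8–O bonds form in one flask. The closest known reactions are Trost asymmetric allylic alkylations of meso-cyclopent-2-ene-1,4-diyl diesters that end in an intramolecular O-allylation (nitronate and β-dicarbonyl annulations) and Pd-catalysed allylic lactonisations by carboxylates; what is new is a carboxylic acid dianion as the C,O-bisnucleophile. The lactone closes in a 5-exo sense onto the π-allyl terminus and, because both substitutions run with double inversion on the same face of the five-membered ring, it can only be cis-fused. C7 is controlled by the ligand (choice of the enantiotopic leaving group), C8 by the substrate (position and face of the second π-allyl complex relative to C7), and C11 stays epimerisable and is without consequence. The step needs C-alkylation before O-alkylation, which the far higher nucleophilicity of the carbanion should secure, and it needs the slower second ionisation to wait until the dianion is consumed, which the temperature ramp should secure.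

Step 2
Reactants: 4
Product: 7 diethyl [(4S,5S)-5-(dimethoxymethyl)-2-oxo-4-(2-oxoethyl)oxolan-3-yl]phosphonate, via aldehyde methoxy-hydroperoxide 5 (not isolated), via acetal methoxy-hydroperoxide 6 (not isolated)
Conditions: O3, CH2Cl2/MeOH (5:1), −78 °C; p-TsOH·H2O (10 mol %), −78 °C → rt; NaHCO3, then Me2S, rt
Reagents that add atoms: ozone [O-][O+]=O; methanol CO
Why: Unsymmetrical ozonolysis (Criegee fragmentation in methanol): the electron-withdrawing allylic lactone oxygen at C8 should steer the primary ozonide to the C9 aldehyde and the C5 carbonyl oxide, so acid acetalises C9 and Me2S then unmasks C5 as the free aldehyde, without touching the stereocentres.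

Step 3
Reactants: 8 methyl bis(2,2,2-trifluoroethyl)phosphonoacetate; 9 tert-butyl(3-iodopropoxy)dimethylsilane
Product: 10 methyl 2-[bis(2,2,2-trifluoroethoxy)phosphoryl]-5-[(tert-butyldimethylsilyl)oxy]pentanoate (racemic)
Conditions: NaH (1.0 equiv), DMSO, rt; then 9, 50 °C
Reagents that add atoms: none
Why: SN2 C-alkylation of the sodium salt of the Still–Gennari phosphonate with a primary iodide, held at mono-alkylation by one equivalent of base.

Step 4
Reactants: 7; 10
Product: 11 methyl (2Z)-2-{3-[(tert-butyldimethylsilyl)oxy]propyl}-4-[(2S,3S)-4-(diethoxyphosphoryl)-2-(dimethoxymethyl)-5-oxooxolan-3-yl]but-2-enoate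
Conditions: 10, KHMDS (1.0 equiv), 18-crown-6, THF, −78 °C; then 7, −78 °C
Reagents that add atoms: none
Why: Still–Gennari olefination should give the (Z)-trisubstituted enoate (C6 cis to the C15 carboxyl, as the ring-trans C4=C5 bond requires), while the less acidic lactone phosphonate stays protonated.

Step 5
Reactants: 11
Product: 13 methyl (2Z)-4-[(2R,3S)-4-(diethoxyphosphoryl)-2-formyl-5-oxooxolan-3-yl]-2-(3-hydroxypropyl)but-2-enoate (trans-lactone), via cis-aldehyde 12 (not isolated)
Conditions: TFA/H2O (4:1), CH2Cl2, 0 °C → rt; NaHCO3 work-up; then DBU (0.1 equiv), CH2Cl2, rt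
Reagents that add atoms: water O
Why: Aqueous acid hydrolyses the dimethyl acetal and the primary silyl ether, and enolisation of the α-acyloxy aldehyde then equilibrates C8 to the more stable trans-4,5-disubstituted lactone (thermodynamic control; C7 is not enolisable), which gives the C7/C8 relationship of the target.

Step 6
Reactants: 13; 14 diethyl (cyanomethyl)phosphonate
Product: 16 methyl (2Z)-4-{(2S,3S)-2-[2-cyano-2-(diethoxyphosphoryl)ethyl]-4-(diethoxyphosphoryl)-5-oxooxolan-3-yl}-2-(3-hydroxypropyl)but-2-enoate (epimers at the two P-bearing carbons), via alkylidene cyanophosphonate 15 (not isolated)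
Conditions: TiCl4 (2.2 equiv), N-methylmorpholine (4.5 equiv), THF, 0 °C; aqueous work-up; then NaBH4, EtOH/THF, −20 → 0 °C
Reagents that add atoms: none
Why: TiCl4/amine Knoevenagel condensation at the C9 aldehyde, followed at once by borohydride 1,4-reduction of the doubly activated alkene, attaches C10 with its nitrile (C14) and phosphonate and makes C9 a CH2 group without touching ester, lactone or C8.

Step 7
Reactants: 16
Product: 17 methyl (2Z)-4-{(2S,3S)-2-[2-cyano-2-(diethoxyphosphoryl)ethyl]-4-(diethoxyphosphoryl)-5-oxooxolan-3-yl}-2-(3-oxopropyl)but-2-enoate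
Conditions: Dess–Martin periodinane, NaHCO3, CH2Cl2, 0 °C → rt
Reagents that add atoms: none
Why: Dess–Martin oxidation of the only hydroxyl group (primary, C1) to the aldehyde under buffered conditions that leave the two C–H-acidic phosphonates alone.

Step 8
Reactants: 17
Product: 18 methyl (3aS,5Z,9E,11aS)-10-cyano-3-(diethoxyphosphoryl)-2-oxo-2,3,3a,4,7,8,11,11a-octahydrocyclodeca[b]furan-6-carboxylate (C3 epimers)
Conditions: LiCl (10 equiv), DBU (3 equiv), MeCN, 1 mM (syringe-pump addition), rt
Reagents that add atoms: none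
Why: Intramolecular Horner–Wadsworth–Emmons reaction (Masamune–Roush conditions, high dilution): the C10 cyanophosphonate anion should close the ten-membered ring on the C1 aldehyde, the ring allowing only the ring-cis (9E) enenitrile, while the lactone phosphonate anion cannot reach the aldehyde without forming a trans-cyclooctene.

Step 9
Reactants: 18
Product: 20 diethyl [(3aS,5Z,9E,11aS)-10-formyl-6-(hydroxymethyl)-2-oxo-2,3,3a,4,7,8,11,11a-octahydrocyclodeca[b]furan-3-yl]phosphonate, via sodium lactone enolate 19 (not isolated)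
Conditions: NaH (1.1 equiv), THF, 0 °C; DIBAL-H (4 equiv), −78 °C; aq. Rochelle salt, then 1 M citric acid, 0 °C
Reagents that add atoms: water O
Why: Prior deprotonation turns the α-phosphono lactone into a hydride-inert stabilised enolate, so DIBAL-H should reduce the (Z)-enoate to the C15 allylic alcohol and the nitrile only to the aldimine, which acidic work-up hydrolyses to the C14 enal; C14 and C15 thus leave the step at different oxidation levels.

Step 10
Reactants: 20
Product: 21 (3aR,5Z,9E,11aS)-6-(hydroxymethyl)-3-methylidene-2-oxo-2,3,3a,4,7,8,11,11a-octahydrocyclodeca[b]furan-10-carbaldehyde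
Conditions: K2CO3 (2 equiv), 37 % aq. HCHO, THF, 0 °C → rt
Reagents that add atoms: formaldehyde C=O
Why: Horner–Wadsworth–Emmons methylenation of the α-phosphono lactone with formaldehyde, the standard mild entry to α-methylene-γ-butyrolactones, run before the base-sensitive chlorohydrin is present.

Step 11
Reactants: 22 methyl (S)-2-methylglycidate
Product: 24 (R)-3-chloro-2-hydroxy-2-methylpropanoic acid, via chlorohydrin methyl ester 23 (not isolated)
Conditions: conc. aq. HCl, 0 °C → rt; then 60 °C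
Reagents that add atoms: hydrogen chloride Cl; water O
Why: Acid-mediated epoxide opening by chloride at the unhindered CH2 carbon (SN2; the quaternary centre is not involved and only its descriptor changes from S to R), followed by acidic ester hydrolysis.

Step 12
Reactants: 21; 24
Product: 25 [(3aR,5Z,9E,11aS)-10-formyl-3-methylidene-2-oxo-2,3,3a,4,7,8,11,11a-octahydrocyclodeca[b]furan-6-yl]methyl (2R)-3-chloro-2-hydroxy-2-methylpropanoate
Conditions: EDC·HCl (1.5 equiv), DMAP (0.2 equiv), CH2Cl2, 0 °C → rt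
Reagents that add atoms: none
Why: Steglich-type esterification of the only hydroxyl group of 21 (primary, allylic, C15); the hindered tertiary hydroxyl of 24 should not compete and the weakly basic conditions should not close the chlorohydrin to the epoxide.

Step 13
Reactants: 25
Product: 26 [(3aR,5Z,9E,11aS)-10-(hydroxymethyl)-3-methylidene-2-oxo-2,3,3a,4,7,8,11,11a-octahydrocyclodeca[b]furan-6-yl]methyl (2R)-3-chloro-2-hydroxy-2-methylpropanoate (target)
Conditions: NaBH4 (1.0 equiv), CeCl3·7H2O (1.1 equiv), MeOH, −78 °C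
Reagents that add atoms: none
Why: Luche reduction: 1,2-selective hydride delivery to the enal should give the C14 allylic alcohol and, at −78 °C, leave the α-methylene lactone, the ester and the alkyl chloride untouched.

**Compound list**

1 | cis-3,5-diacetoxycyclopent-1-ene [(1R,3S)-cyclopent-4-ene-1,3-diyl diacetate, meso] | CC(=O)O[C@H]1C=C[C@@H](OC(C)=O)C1 | starting material
2 | diethylphosphonoacetic acid | CCOP(=O)(OCC)CC(=O)O | starting material
3 | lithium 2-[(1S,4R)-4-acetoxycyclopent-2-en-1-yl]-2-(diethoxyphosphoryl)acetate | [Li+].[O-]C(=O)C(P(=O)(OCC)OCC)[C@@H]1C=C[C@H](OC(C)=O)C1 | intermediate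
4 | diethyl [(3aS,6aR)-2-oxo-3,3a,4,6a-tetrahydro-2H-cyclopenta[b]furan-3-yl]phosphonate (C3 epimers) | CCOP(=O)(OCC)C1C(=O)O[C@@H]2C=CC[C@H]12 | intermediate
5 | diethyl [(4S,5S)-5-formyl-4-(2-hydroperoxy-2-methoxyethyl)-2-oxooxolan-3-yl]phosphonate | CCOP(=O)(OCC)C1C(=O)O[C@H](C=O)[C@@H]1CC(OC)OO | intermediate
6 | diethyl [(4S,5S)-5-(dimethoxymethyl)-4-(2-hydroperoxy-2-methoxyethyl)-2-oxooxolan-3-yl]phosphonate | CCOP(=O)(OCC)C1C(=O)O[C@H](C(OC)OC)[C@@H]1CC(OC)OO | intermediate
7 | diethyl [(4S,5S)-5-(dimethoxymethyl)-2-oxo-4-(2-oxoethyl)oxolan-3-yl]phosphonate | CCOP(=O)(OCC)C1C(=O)O[C@H](C(OC)OC)[C@@H]1CC=O | intermediate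
8 | methyl bis(2,2,2-trifluoroethyl)phosphonoacetate | COC(=O)CP(=O)(OCC(F)(F)F)OCC(F)(F)F | starting material
9 | tert-butyl(3-iodopropoxy)dimethylsilane | CC(C)(C)[Si](C)(C)OCCCI | starting material
10 | methyl 2-[bis(2,2,2-trifluoroethoxy)phosphoryl]-5-[(tert-butyldimethylsilyl)oxy]pentanoate (racemic) | COC(=O)C(CCCO[Si](C)(C)C(C)(C)C)P(=O)(OCC(F)(F)F)OCC(F)(F)F | intermediate
11 | methyl (2Z)-2-{3-[(tert-butyldimethylsilyl)oxy]propyl}-4-[(2S,3S)-4-(diethoxyphosphoryl)-2-(dimethoxymethyl)-5-oxooxolan-3-yl]but-2-enoate | CCOP(=O)(OCC)C1C(=O)O[C@H](C(OC)OC)[C@@H]1C/C=C(/CCCO[Si](C)(C)C(C)(C)C)C(=O)OC | intermediate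
12 | methyl (2Z)-4-[(2S,3S)-4-(diethoxyphosphoryl)-2-formyl-5-oxooxolan-3-yl]-2-(3-hydroxypropyl)but-2-enoate (cis-lactone) | CCOP(=O)(OCC)C1C(=O)O[C@H](C=O)[C@@H]1C/C=C(/CCCO)C(=O)OC | intermediate
13 | methyl (2Z)-4-[(2R,3S)-4-(diethoxyphosphoryl)-2-formyl-5-oxooxolan-3-yl]-2-(3-hydroxypropyl)but-2-enoate (trans-lactone) | CCOP(=O)(OCC)C1C(=O)O[C@@H](C=O)[C@@H]1C/C=C(/CCCO)C(=O)OC | intermediate
14 | diethyl (cyanomethyl)phosphonate | CCOP(=O)(CC#N)OCC | starting material
15 | methyl (2Z)-4-{(2R,3S)-2-[2-cyano-2-(diethoxyphosphoryl)ethenyl]-4-(diethoxyphosphoryl)-5-oxooxolan-3-yl}-2-(3-hydroxypropyl)but-2-enoate (alkylidene E/Z mixture) | CCOP(=O)(OCC)C1C(=O)O[C@@H](C=C(C#N)P(=O)(OCC)OCC)[C@@H]1C/C=C(/CCCO)C(=O)OC | intermediate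
16 | methyl (2Z)-4-{(2S,3S)-2-[2-cyano-2-(diethoxyphosphoryl)ethyl]-4-(diethoxyphosphoryl)-5-oxooxolan-3-yl}-2-(3-hydroxypropyl)but-2-enoate | CCOP(=O)(OCC)C1C(=O)O[C@@H](CC(C#N)P(=O)(OCC)OCC)[C@@H]1C/C=C(/CCCO)C(=O)OC | intermediate
17 | methyl (2Z)-4-{(2S,3S)-2-[2-cyano-2-(diethoxyphosphoryl)ethyl]-4-(diethoxyphosphoryl)-5-oxooxolan-3-yl}-2-(3-oxopropyl)but-2-enoate | CCOP(=O)(OCC)C1C(=O)O[C@@H](CC(C#N)P(=O)(OCC)OCC)[C@@H]1C/C=C(/CCC=O)C(=O)OC | intermediate
18 | methyl (3aS,5Z,9E,11aS)-10-cyano-3-(diethoxyphosphoryl)-2-oxo-2,3,3a,4,7,8,11,11a-octahydrocyclodeca[b]furan-6-carboxylate | CCOP(=O)(OCC)C1C(=O)O[C@H]2C/C(C#N)=C\CC/C(C(=O)OC)=C/C[C@H]12 | intermediate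
19 | sodium (3aS,5Z,9E,11aS)-10-cyano-3-(diethoxyphosphoryl)-6-(methoxycarbonyl)-3a,4,7,8,11,11a-hexahydrocyclodeca[b]furan-2-olate | [Na+].CCOP(=O)(OCC)C1=C([O-])O[C@H]2C/C(C#N)=C\CC/C(C(=O)OC)=C/C[C@H]12 | intermediate
20 | diethyl [(3aS,5Z,9E,11aS)-10-formyl-6-(hydroxymethyl)-2-oxo-2,3,3a,4,7,8,11,11a-octahydrocyclodeca[b]furan-3-yl]phosphonate | CCOP(=O)(OCC)C1C(=O)O[C@H]2C/C(C=O)=C\CC/C(CO)=C/C[C@H]12 | intermediate
21 | (3aR,5Z,9E,11aS)-6-(hydroxymethyl)-3-methylidene-2-oxo-2,3,3a,4,7,8,11,11a-octahydrocyclodeca[b]furan-10-carbaldehyde | C=C1C(=O)O[C@H]2C/C(C=O)=C\CC/C(CO)=C/C[C@H]12 | intermediate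
22 | methyl (S)-2-methylglycidate [methyl (2S)-2-methyloxirane-2-carboxylate] | COC(=O)[C@@](C)(O1)C1 | starting material
23 | methyl (R)-3-chloro-2-hydroxy-2-methylpropanoate | COC(=O)[C@@](C)(O)CCl | intermediate
24 | (R)-3-chloro-2-hydroxy-2-methylpropanoic acid | OC(=O)[C@@](C)(O)CCl | intermediate
25 | [(3aR,5Z,9E,11aS)-10-formyl-3-methylidene-2-oxo-2,3,3a,4,7,8,11,11a-octahydrocyclodeca[b]furan-6-yl]methyl (2R)-3-chloro-2-hydroxy-2-methylpropanoate | C=C1C(=O)O[C@H]2C/C(C=O)=C\CC/C(COC(=O)[C@@](C)(O)CCl)=C/C[C@H]12 | intermediate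
26 | [(3aR,5Z,9E,11aS)-10-(hydroxymethyl)-3-methylidene-2-oxo-2,3,3a,4,7,8,11,11a-octahydrocyclodeca[b]furan-6-yl]methyl (2R)-3-chloro-2-hydroxy-2-methylpropanoate | C=C1C(=O)O[C@H]2C/C(CO)=C\CC/C(COC(=O)[C@@](C)(O)CCl)=C/C[C@H]12 | target

**Step count and risks**

Total step count: 13. Longest linear sequence: 11 steps (1, 2, 4, 5, 6, 7, 8, 9, 10, 12, 13).

Steps most likely to fail:

1. Step 1 (Proposed new method). The hard lithium dianion may transfer an acyl group from the acetates of 1 instead of attacking the π-allyl complex, the carboxylate may O-allylate before the carbanion, or tight ion pairing may erode the enantioselection. The fallback uses known reaction types only, sets out from 1 and 2 and comes back at 4. Acid 2 is esterified with 2-(trimethylsilyl)ethanol (DCC, DMAP) to 2-(trimethylsilyl)ethyl (diethoxyphosphoryl)acetate F1. Its sodium salt (NaH, THF) serves as an ordinary soft nucleophile in the Trost asymmetric allylic alkylation of 1 (same catalyst, 0 °C) and should give 2-(trimethylsilyl)ethyl 2-[(1S,4R)-4-acetoxycyclopent-2-en-1-yl]-2-(diethoxyphosphoryl)acetate F2. TBAF is then added to the same flask; the silylethyl ester is cleaved and the tetrabutylammonium carboxylate F3 closes the lactone on the second π-allyl complex at 40 °C to give 4, so both bonds still form in one operation.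

2. Step 8. Intermolecular olefination (oligomerisation) may outrun closure of the strained ten-membered ring, or the competing lactone phosphonate anion may consume the aldehyde. The fallback sets out from 13 and comes back at 18; it replaces the phosphonate olefination by a decarboxylative condensation. 13 is condensed with cyanoacetic acid (piperidinium acetate, EtOH, rt) to the alkylidene cyanoacetic acid F4, which is reduced in the same flask (NaBH4) to the substituted cyanoacetic acid F5. Dess–Martin oxidation gives the aldehyde acid F6. The ring is then closed by a Knoevenagel condensation in the Doebner modification (piperidine, pyridine, 1 mM, 60 °C), in which reversible addition to the iminium ion is followed by irreversible loss of CO2 and water, to give 18.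

3. Step 2. The primary ozonide may fragment with low or reversed regioselectivity, so that the acetal and the free aldehyde end up on the wrong arms. The fallback sets out from 4 and comes back at 16; the regioisomer is elaborated in the reverse order, so material of either regiochemistry converges. The same three-stage ozonolysis then passes through the regioisomeric aldehyde methoxy-hydroperoxide F7 and acetal methoxy-hydroperoxide F8 and gives the C9 aldehyde C5 acetal F9. DBU equilibration gives the trans-aldehyde F10. Knoevenagel condensation with 14 under piperidinium acetate (no TiCl4, which would ionise the acetal) gives the alkylidene F11, and NaBH4 the cyanophosphonate F12. Aqueous TFA frees the C5 aldehyde F13, Still–Gennari olefination with 10 gives the silyl ether F14, and AcOH/THF/H2O removes the silyl group to give 16.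

Further compounds
F1 | step 1 | 2-(trimethylsilyl)ethyl (diethoxyphosphoryl)acetate | CCOP(=O)(OCC)CC(=O)OCC[Si](C)(C)C
F2 | step 1 | 2-(trimethylsilyl)ethyl 2-[(1S,4R)-4-acetoxycyclopent-2-en-1-yl]-2-(diethoxyphosphoryl)acetate | CCOP(=O)(OCC)C(C(=O)OCC[Si](C)(C)C)[C@@H]1C=C[C@H](OC(C)=O)C1
F3 | step 1 | tetrabutylammonium 2-[(1S,4R)-4-acetoxycyclopent-2-en-1-yl]-2-(diethoxyphosphoryl)acetate | CCCC[N+](CCCC)(CCCC)CCCC.[O-]C(=O)C(P(=O)(OCC)OCC)[C@@H]1C=C[C@H](OC(C)=O)C1
F4 | step 8 | 2-cyano-3-{(2S,3S)-4-(diethoxyphosphoryl)-3-[(2Z)-3-(methoxycarbonyl)-6-hydroxyhex-2-en-1-yl]-5-oxooxolan-2-yl}prop-2-enoic acid | CCOP(=O)(OCC)C1C(=O)O[C@@H](C=C(C#N)C(=O)O)[C@@H]1C/C=C(/CCCO)C(=O)OC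
F5 | step 8 | 2-cyano-3-{(2S,3S)-4-(diethoxyphosphoryl)-3-[(2Z)-3-(methoxycarbonyl)-6-hydroxyhex-2-en-1-yl]-5-oxooxolan-2-yl}propanoic acid | CCOP(=O)(OCC)C1C(=O)O[C@@H](CC(C#N)C(=O)O)[C@@H]1C/C=C(/CCCO)C(=O)OC
F6 | step 8 | 2-cyano-3-{(2S,3S)-4-(diethoxyphosphoryl)-3-[(2Z)-3-(methoxycarbonyl)-6-oxohex-2-en-1-yl]-5-oxooxolan-2-yl}propanoic acid | CCOP(=O)(OCC)C1C(=O)O[C@@H](CC(C#N)C(=O)O)[C@@H]1C/C=C(/CCC=O)C(=O)OC
F7 | step 2 | diethyl [(4S,5S)-5-(hydroperoxy(methoxy)methyl)-2-oxo-4-(2-oxoethyl)oxolan-3-yl]phosphonate | CCOP(=O)(OCC)C1C(=O)O[C@H](C(OC)OO)[C@@H]1CC=O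
F8 | step 2 | diethyl [(4S,5S)-4-(2,2-dimethoxyethyl)-5-(hydroperoxy(methoxy)methyl)-2-oxooxolan-3-yl]phosphonate | CCOP(=O)(OCC)C1C(=O)O[C@H](C(OC)OO)[C@@H]1CC(OC)OC
F9 | step 2 | diethyl [(4S,5S)-4-(2,2-dimethoxyethyl)-5-formyl-2-oxooxolan-3-yl]phosphonate (cis) | CCOP(=O)(OCC)C1C(=O)O[C@H](C=O)[C@@H]1CC(OC)OC
F10 | step 2 | diethyl [(4S,5R)-4-(2,2-dimethoxyethyl)-5-formyl-2-oxooxolan-3-yl]phosphonate (trans) | CCOP(=O)(OCC)C1C(=O)O[C@@H](C=O)[C@@H]1CC(OC)OC
F11 | step 2 | diethyl {(4S,5R)-5-[2-cyano-2-(diethoxyphosphoryl)ethenyl]-4-(2,2-dimethoxyethyl)-2-oxooxolan-3-yl}phosphonate | CCOP(=O)(OCC)C1C(=O)O[C@@H](C=C(C#N)P(=O)(OCC)OCC)[C@@H]1CC(OC)OC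
F12 | step 2 | diethyl {(4S,5S)-5-[2-cyano-2-(diethoxyphosphoryl)ethyl]-4-(2,2-dimethoxyethyl)-2-oxooxolan-3-yl}phosphonate | CCOP(=O)(OCC)C1C(=O)O[C@@H](CC(C#N)P(=O)(OCC)OCC)[C@@H]1CC(OC)OC
F13 | step 2 | diethyl {(4S,5S)-5-[2-cyano-2-(diethoxyphosphoryl)ethyl]-2-oxo-4-(2-oxoethyl)oxolan-3-yl}phosphonate | CCOP(=O)(OCC)C1C(=O)O[C@@H](CC(C#N)P(=O)(OCC)OCC)[C@@H]1CC=O
F14 | step 2 | methyl (2Z)-2-{3-[(tert-butyldimethylsilyl)oxy]propyl}-4-{(2S,3S)-2-[2-cyano-2-(diethoxyphosphoryl)ethyl]-4-(diethoxyphosphoryl)-5-oxooxolan-3-yl}but-2-enoate | CCOP(=O)(OCC)C1C(=O)O[C@@H](CC(C#N)P(=O)(OCC)OCC)[C@@H]1C/C=C(/CCCO[Si](C)(C)C(C)(C)C)C(=O)OC
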